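# Proposed synthesis of (2S)-7-hydroxy-2-[(3R,4S)-3,4,8-trihydroxy-2,2-dimethylchroman-6-yl]chroman-4-one (16)

Assumption: 5-bromo-2,3-dihydroxybenzaldehyde (1) and 7-hydroxychromone (13) are taken as catalogue compounds; the absolute sense of the two chiral catalysts (steps 5 and 10) is assigned by analogy and is to be confirmed on the first run, the antipodal catalyst being available in both cases.

## The problem

Compound 16 is a (2S)-7-hydroxyflavanone (ring A the resorcinol-type benzene ring, ring C the pyranone) whose C2 aryl group, ring B, is also the benzene ring of a 2,2-dimethylchromane with ring D as its pyran ring; ring B carries the flavanone at C6, a phenol at C8 and, through ring D, a trans-3,4-diol. Three stereocentres must be set: C2 of ring C (S), and C3 (R) and C4 (S) of ring D. C3 and C4 are neighbours, so one can direct the other, whereas C2 lies across ring B from them and needs its own reagent control. The molecule tolerates neither extreme of pH: base opens ring C to the 2′-hydroxychalcone by a retro-oxa-Michael reaction and erases C2, and strong acid ionises the benzylic C4–OH, which is activated by the ortho ring oxygen O1, with epimerisation, solvolysis or dehydration as the result. Ring B, with O1 and the C8 hydroxyl in a catechol arrangement, is easily oxidised, so late oxidations are unwelcome and all protecting groups should leave together under mild acid. The feature that opens a short route is the C3–C4 bond of ring D: both carbons bear oxygen, C4 is bonded to ring B, C3 to the quaternary C2, and O1 ties the two ends together. With C4 at the ketone level this bond is an acyloin linkage between an aryl acyl carbon and a carbinol carbon derived from an aldehyde without α-hydrogen, that is, the product of an intramolecular crossed benzoin reaction of a dialdehyde.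

## Retrosynthesis

**Protecting groups (16 from 15).** No skeletal bond is cut. The two phenols are masked as methoxymethyl (MOM) ethers and the diol as its bis(tert-butyldimethylsilyl) (TBS) ether in 15. All four groups fall to dilute aqueous acid in one operation, which the flavanone tolerates where base would not. Silyl ethers are preferred on the diol to alkyl MOM ethers (stronger acid needed at a benzylic carbinol) and to esters (basic removal, incompatible with n-BuLi). Benzyl ethers on the phenols would need a hydrogenolysis that endangers the benzylic C4–O and C2–O1 bonds. The forward step must cleave acetals and silyl ethers without ionising C4.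

**Flavanone C2 to ring B (15 from 12 and 14).** The bond between C2 of ring C and C6 of the chromane is cut, giving the arylboronic acid 12 and 7-(methoxymethoxy)chromone 14. The neighbouring cut at O1–C2 (oxa-Michael closure of a chalcone) is under thermodynamic control and hard to make enantioselective without extra activating groups. The cut at C8a–O1 needs an open-chain stereocentre built separately. The C–C cut divides the molecule into halves of similar size and creates C2 in the joining step under catalyst control. The forward reaction must transfer the aryl group to one face of a donor-substituted chromone under conditions that never become basic.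

**Boron from bromine, diol masked (12 from 9 from 8).** The C–B bond is traced to the C–Br bond of 9 (lithium–bromine exchange, borate quench), and the silyl ethers to the free trans-diol 8. The bromine is bought with the starting material, sits para to the oxygen that becomes O1, and is inert to every earlier step. The forward steps only have to keep the two carbinols covered while the aryllithium exists.

**C4 carbinol from ketone (8 from 7).** The C4–H bond is cut, leaving the ketol 7 with one stereocentre instead of two. The C3 hydroxyl is the control element: hydride delivered from boron bound to that oxygen arrives on its face and leaves the new hydroxyl trans. An undirected reduction is expected to favour the cis isomer, so the forward step must be truly intramolecular.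

**Key disconnection, C3–C4 (7 from 6).** The acyloin bond of ring D is cut to the dialdehyde 6. Neighbouring options are the O1–C2 cut (an epoxide opening) and oxidation of a chromene C3=C4 bond. The acyloin cut removes ring D, the only C–C bond of this half that is not bought, and the C3 stereocentre in one operation, and leaves an achiral, non-enolisable precursor. The forward reaction asks the aryl aldehyde to become the acyl anion and the aliphatic aldehyde to accept it, with face selection by a chiral carbene and without epimerisation of the secondary ketol.

**The aryl ether and the oxidation levels (6 from 5 from 4 from 2 and 3).** The O–C(Me)2 bond is cut to the salicylaldehyde 2 and ethyl 2-bromo-2-methylpropanoate 3, which supplies the quaternary carbon and the future C3 at the ester level. A half-reduction of the ester beside a free aryl aldehyde would need that aldehyde masked and unmasked. Reducing both carbonyls to the diol 5 and oxidising both alcohols together is one step shorter and avoids acid on the MOM ether.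

**Protected building blocks (2 from 1; 14 from 13).** Only O–CH2OMe bonds are cut. In 1 the two phenols differ enough (one chelated and conjugated to the formyl group, one not) for a selective mono-alkylation. 13 has a single phenol.

## Roads not taken

**Alternative 1: copper O-arylation closes ring C.** The cut is the aryl ether bond O1–C8a of ring C. In the forward direction (1S,3S)-1-[2-bromo-4-(methoxymethoxy)phenyl]-3-[8-(methoxymethoxy)-2,2-dimethyl-2H-chromen-6-yl]propane-1,3-diol A2 would cyclise under CuI, 3,4,7,8-tetramethyl-1,10-phenanthroline and Cs2CO3. The hydroxyl on the chromenyl-bearing carbon of A2 displaces the ortho bromide and gives (2S,4S)-7-(methoxymethoxy)-2-[8-(methoxymethoxy)-2,2-dimethyl-2H-chromen-6-yl]chroman-4-ol A1.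
- Merits: the C–O bond at the stereocentre is never broken, so C2 is retained. With C4 at the alcohol level there is no chalcone pathway during closure. The other hydroxyl of A2 could only close a four-membered ring, so chemoselectivity is built in.
- Weak points: A2 needs two stereocentres, one of which is destroyed when C4 is oxidised. A1 still needs that oxidation and a trans-dihydroxylation of its chromene double bond, carried out late on an electron-rich ring B or in the presence of the base-sensitive flavanone. The chromene must survive hot carbonate and copper. The route is linear.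
- Comparison: on C2 this road is the safer one, since it does not depend on a conjugate addition to a deactivated chromone. Its ring-D diol would rest on Jacobsen epoxidation of a 2,2-dimethylchromene with a chiral (salen)MnCl complex, which is better precedented than an aldehyde-acceptor benzoin. Against this the chosen plan sets convergence (two halves joined in one catalytic step), no stereocentre made and then discarded, and ring-D stereochemistry finished on a small bromoarene before the flavanone exists.

**Alternative 2: ring A folded from a pyranone-masked polyketide chain.** The cut is C4a–C5 of ring A, so the benzene ring is made last. Under mild base the dienolate carbon of (2S)-6-[(3E)-4-methoxy-2-oxobut-3-en-1-yl]-2-[(3R,4S)-3,4,8-tris(methoxymethoxy)-2,2-dimethylchroman-6-yl]-2,3-dihydro-4H-pyran-4-one A4 would add to the β-carbon of the methoxy enone. Loss of methanol and enolisation would give (2S)-7-hydroxy-2-[(3R,4S)-3,4,8-tris(methoxymethoxy)-2,2-dimethylchroman-6-yl]chroman-4-one A3. Acid cleavage of the three MOM ethers of A3 would then complete 16.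
- Merits: C2 could come from an asymmetric hetero-Diels–Alder reaction of an aryl aldehyde, a dependable entry to 2-aryl-dihydropyranones. The 7-hydroxy pattern of A3 follows from the chain. No chromone acceptor is needed.
- Weak points: A4 has several electrophilic and acidic sites. The base that makes the dienolate can also expel O1 by β-elimination, the same ring opening that threatens flavanones, and so erase C2. The side chain and its β-methoxy enone are delicate to install. The whole ring-D diol is carried through to A3 as MOM ethers, two of them on carbinols and one of these benzylic, which need stronger acid at the end than aryl MOM ethers do. A benzene ring that can be bought is built instead.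
- Comparison: in enantiocontrol at C2 the hetero-Diels–Alder entry is probably at least as dependable as the palladium-catalysed addition. The chosen plan sets against it a purchased ring A, a clearly shorter sequence and a milder last step than the one A3 would need.

**Alternative 3: phenol opens a threo epoxy alcohol 6-endo.** The cut is O1–C2 of ring D. With catalytic camphorsulfonic acid the phenol of 4-bromo-2-{(S)-(tert-butyldimethylsilyloxy)[(2R)-3,3-dimethyloxiran-2-yl]methyl}-6-(methoxymethoxy)phenol A6 would attack the dimethyl-substituted epoxide carbon. This gives (3R,4S)-6-bromo-4-(tert-butyldimethylsilyloxy)-8-(methoxymethoxy)-2,2-dimethylchroman-3-ol A5, with C3 untouched.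
- Merits: only long-established reactions are used. The two stereocentres of A6 would come from an enantioselective carbonyl addition or reduction followed by an allylic-strain-controlled, hydroxyl-directed epoxidation. Acid favours attack at the tertiary carbon, and the silyloxy group next to the other epoxide carbon disfavours the 5-exo mode. Silylation of A5 would give 9, so this road merges with the chosen one.
- Weak points: 5-exo closure to a dihydrobenzofuran is the usual competitor. The carbinol from which A6 derives is benzylic, allylic and ortho to a phenol oxygen, so it ionises easily. Two phenol oxygens and a carbinol need orthogonal protection, which adds steps.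
- Comparison: every step of this road is better precedented than the key step chosen here. The chosen plan sets against that a single catalytic step that makes the ring, the C–C bond and the stereocentre from an achiral dialdehyde, a phenol oxygen that serves as the tether from the start, and no doubly activated carbinol on the way.

Key step: step 5

## Route

Step 1
Reactants: 1 5-bromo-2,3-dihydroxybenzaldehyde
Product: 2 5-bromo-2-hydroxy-3-(methoxymethoxy)benzaldehyde
Conditions: NaH (2.2 equiv), DMF, 0 °C; MOMCl (1.0 equiv), 0 °C to rt; aq. NH4Cl
Reagents that add atoms: chloromethyl methyl ether (MOMCl), COCCl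
Why: Williamson ether synthesis on the dianion: the 3-phenoxide, neither conjugated with nor chelated to the formyl group, is the more nucleophilic oxygen, so one equivalent of MOMCl should alkylate it and leave the hydrogen-bonded 2-OH free; this selectivity is established for 2,3-dihydroxybenzaldehyde.

Step 2
Reactants: 2 5-bromo-2-hydroxy-3-(methoxymethoxy)benzaldehyde; 3 ethyl 2-bromo-2-methylpropanoate
Product: 4 ethyl 2-[4-bromo-2-formyl-6-(methoxymethoxy)phenoxy]-2-methylpropanoate
Conditions: 3 (3 equiv), Cs2CO3 (2.5 equiv), DMF, 60 °C
Reagents that add atoms: none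
Why: Williamson-type O-alkylation of a phenoxide by an α-bromoisobutyrate, the standard entry to 2-aryloxy-2-methylpropanoates; the caesium phenoxide in DMF and an excess of 3 offset the hindrance of the doubly ortho-substituted oxygen and the loss of 3 by elimination. The aldehyde has no α-hydrogen and is inert to carbonate.

Step 3
Reactants: 4 ethyl 2-[4-bromo-2-formyl-6-(methoxymethoxy)phenoxy]-2-methylpropanoate
Product: 5 2-[4-bromo-2-(hydroxymethyl)-6-(methoxymethoxy)phenoxy]-2-methylpropan-1-ol
Conditions: i-Bu2AlH (4.5 equiv), CH2Cl2, −78 to 0 °C; aq. potassium sodium tartrate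
Reagents that add atoms: none
Why: Hydride reduction of the aldehyde and the ester to the two primary alcohols; i-Bu2AlH at low temperature leaves the aryl bromide and the MOM ether untouched. Taking both carbonyls down avoids masking the aryl aldehyde for a selective ester reduction.

Step 4
Reactants: 5 2-[4-bromo-2-(hydroxymethyl)-6-(methoxymethoxy)phenoxy]-2-methylpropan-1-ol
Product: 6 5-bromo-3-(methoxymethoxy)-2-[(2-methyl-1-oxopropan-2-yl)oxy]benzaldehyde
Conditions: (COCl)2 (3 equiv), DMSO (6 equiv), CH2Cl2, −78 °C; Et3N (10 equiv), −78 to 0 °C
Reagents that add atoms: none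
Why: Swern oxidation: both alcohols are turned into alkoxysulfonium ions at −78 °C before the base is added, so the two aldehydes form together and no hydroxy aldehyde is left to close to a seven-membered lactol and be over-oxidised. The α-quaternary aldehyde cannot enolise.

Step 5
Reactants: 6 5-bromo-3-(methoxymethoxy)-2-[(2-methyl-1-oxopropan-2-yl)oxy]benzaldehyde
Product: 7 (3S)-6-bromo-3-hydroxy-8-(methoxymethoxy)-2,2-dimethylchroman-4-one
Conditions: (5aS,10bR)-2-(pentafluorophenyl)-5a,10b-dihydro-4H,6H-indeno[2,1-b][1,2,4]triazolo[4,3-d][1,4]oxazin-2-ium tetrafluoroborate (10 mol %), i-Pr2NEt (10 mol %), toluene (0.05 M), 0 °C to rt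
Reagents that add atoms: none
Why: The free carbene adds to the aryl aldehyde of 6 and proton transfer gives the Breslow intermediate, an acyl anion equivalent at the future C4. Its nucleophilic carbon attacks the tethered aldehyde carbon (future C3) in a 6-exo-trig closure that forms ring D; proton transfer to the new alkoxide and loss of the carbene release the aryl ketone 7. The closest known reaction type is the enantioselective carbene-catalysed intramolecular crossed benzoin of 2-(2-oxoalkoxy)benzaldehydes to 3-hydroxychroman-4-ones, together with carbene-catalysed benzoin cyclisations of dialdehydes; this step joins the two by using an aldehyde as the tethered acceptor. The new stereocentre C3 is set by the chiral carbene: in the hydrogen-bonded transition state the indane wall blocks one face of the enaminol, and the acceptor turns its hydrogen, not the C(Me)2O arm, towards the N-aryl group, which exposes one face of the aldehyde. The (5aS,10bR) salt is the first choice; because the sense of induction cannot be carried over safely from ketone acceptors, it is to be assigned on the first run by correlation, and the antipodal salt is used if the (3R) ketol results. Two selectivities are needed: role selectivity, secured because the aliphatic aldehyde has a fully substituted α-carbon, cannot enolise and is too hindered to form its own Breslow intermediate readily; and configurational integrity of the secondary ketol, secured by a weakly basic medium (acidic triazolium, catalytic amine), low temperature and short contact time. The gem-dimethyl group favours the folded conformer (Thorpe–Ingold effect), and dilution further suppresses intermolecular benzoin formation.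

Step 6
Reactants: 7 (3S)-6-bromo-3-hydroxy-8-(methoxymethoxy)-2,2-dimethylchroman-4-one
Product: 8 (3R,4S)-6-bromo-8-(methoxymethoxy)-2,2-dimethylchromane-3,4-diol
Conditions: Me4NBH(OAc)3 (5 equiv), MeCN/AcOH (1:1), −20 °C to rt; aq. potassium sodium tartrate
Reagents that add atoms: none
Why: Evans–Saksena hydroxyl-directed reduction: exchange of an acetate on boron for the C3 hydroxyl gives an alkoxyborohydride that delivers hydride within the molecule to C4 on the face of the C3 oxygen, so the new hydroxyl is trans to it, (4S); the C3 descriptor changes from S to R only through the priority change at C4. The free reagent is too weak to reduce the electron-rich chromanone carbonyl by itself, and directed reductions of cyclic α-hydroxy ketones to trans-1,2-diols are the precedent.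

Step 7
Reactants: 8 (3R,4S)-6-bromo-8-(methoxymethoxy)-2,2-dimethylchromane-3,4-diol
Product: 9 (3R,4S)-6-bromo-3,4-bis(tert-butyldimethylsilyloxy)-8-(methoxymethoxy)-2,2-dimethylchromane
Conditions: TBSOTf (3 equiv), 2,6-lutidine (5 equiv), CH2Cl2, −78 to 0 °C
Reagents that add atoms: tert-butyldimethylsilyl trifluoromethanesulfonate (TBSOTf), CC(C)(C)[Si](C)(C)OS(=O)(=O)C(F)(F)F
Why: Silylation of both secondary alcohols with the silyl triflate and a hindered pyridine base, the standard method for hindered carbinols; the low temperature protects the aryl MOM ether from the Lewis-acidic triflate.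

Step 8
Reactants: 9 (3R,4S)-6-bromo-3,4-bis(tert-butyldimethylsilyloxy)-8-(methoxymethoxy)-2,2-dimethylchromane
Product: 12 [(3R,4S)-3,4-bis(tert-butyldimethylsilyloxy)-8-(methoxymethoxy)-2,2-dimethylchroman-6-yl]boronic acid, via aryllithium 10 (not isolated), via lithium aryltriisopropoxyborate 11 (not isolated)
Conditions: B(Oi-Pr)3 (1.5 equiv), THF/toluene, −78 °C; n-BuLi (1.1 equiv), −78 to −20 °C; aq. NH4Cl
Reagents that add atoms: triisopropyl borate, CC(C)OB(OC(C)C)OC(C)C; water, O
Why: Lithium–bromine exchange at −78 °C is faster than ortho-lithiation beside the MOM ether and than attack of n-BuLi on the borate, so the aryllithium is trapped as it forms (in-situ quench); hydrolysis of the ate complex near neutral pH gives the boronic acid. The stereocentres are not involved.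

Step 9
Reactants: 13 7-hydroxy-4H-chromen-4-one
Product: 14 7-(methoxymethoxy)-4H-chromen-4-one
Conditions: MOMCl (1.5 equiv), i-Pr2NEt (2 equiv), CH2Cl2, 0 °C to rt
Reagents that add atoms: chloromethyl methyl ether (MOMCl), COCCl
Why: Williamson-type etherification of an acidic phenol with MOMCl and a tertiary amine; the chromone is inert to these conditions.

Step 10
Reactants: 12 [(3R,4S)-3,4-bis(tert-butyldimethylsilyloxy)-8-(methoxymethoxy)-2,2-dimethylchroman-6-yl]boronic acid; 14 7-(methoxymethoxy)-4H-chromen-4-one
Product: 15 (2S)-2-[(3R,4S)-3,4-bis(tert-butyldimethylsilyloxy)-8-(methoxymethoxy)-2,2-dimethylchroman-6-yl]-7-(methoxymethoxy)chroman-4-one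
Conditions: 14 (1.5 equiv), Pd(OCOCF3)2 (5 mol %), (R)-4-tert-butyl-2-(pyridin-2-yl)-4,5-dihydrooxazole [(R)-t-BuPyOx] (6 mol %), NH4PF6 (30 mol %), H2O (5 equiv), ClCH2CH2Cl, 60 °C
Reagents that add atoms: none
Why: Asymmetric conjugate addition of an arylboronic acid to a chromone catalysed by a cationic divalent palladium–pyridine-oxazoline complex: transmetalation, enantio-determining insertion of the chromone C2=C3 bond into the aryl–palladium bond, and protonolysis of the palladium enolate by water, with no base present, so the flavanone cannot open. The new C2 centre is set by the ligand, the ring-D centres being too remote to interfere; by analogy with the sense on β-substituted cyclic enones the (R)-ligand should give (2S), to be confirmed with 14 and a simple arylboronic acid. The boronic acid has no ortho substituent, which this catalyst requires.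

Step 11
Reactants: 15 (2S)-2-[(3R,4S)-3,4-bis(tert-butyldimethylsilyloxy)-8-(methoxymethoxy)-2,2-dimethylchroman-6-yl]-7-(methoxymethoxy)chroman-4-one
Product: 16 (2S)-7-hydroxy-2-[(3R,4S)-3,4,8-trihydroxy-2,2-dimethylchroman-6-yl]chroman-4-one
Conditions: 3 M aq. HCl, THF, rt to 40 °C
Reagents that add atoms: none
Why: Acid hydrolysis of two aryl MOM acetals and two secondary TBS ethers in one operation; water is the only nucleophile, so a transient C4 cation can only return to a diol, and the absence of base keeps ring C closed and C2 intact.

## Compound list

1 | 5-bromo-2,3-dihydroxybenzaldehyde | O=Cc1cc(Br)cc(O)c1O | starting material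
2 | 5-bromo-2-hydroxy-3-(methoxymethoxy)benzaldehyde | O=Cc1cc(Br)cc(OCOC)c1O | intermediate
3 | ethyl 2-bromo-2-methylpropanoate | CCOC(=O)C(C)(C)Br | starting material
4 | ethyl 2-[4-bromo-2-formyl-6-(methoxymethoxy)phenoxy]-2-methylpropanoate | CCOC(=O)C(C)(C)Oc1c(C=O)cc(Br)cc1OCOC | intermediate
5 | 2-[4-bromo-2-(hydroxymethyl)-6-(methoxymethoxy)phenoxy]-2-methylpropan-1-ol | OCc1cc(Br)cc(OCOC)c1OC(C)(C)CO | intermediate
6 | 5-bromo-3-(methoxymethoxy)-2-[(2-methyl-1-oxopropan-2-yl)oxy]benzaldehyde | O=Cc1cc(Br)cc(OCOC)c1OC(C)(C)C=O | intermediate
7 | (3S)-6-bromo-3-hydroxy-8-(methoxymethoxy)-2,2-dimethylchroman-4-one | CC1(C)Oc2c(OCOC)cc(Br)cc2C(=O)[C@H]1O | intermediate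
8 | (3R,4S)-6-bromo-8-(methoxymethoxy)-2,2-dimethylchromane-3,4-diol (trans) | CC1(C)Oc2c(OCOC)cc(Br)cc2[C@H](O)[C@H]1O | intermediate
9 | (3R,4S)-6-bromo-3,4-bis(tert-butyldimethylsilyloxy)-8-(methoxymethoxy)-2,2-dimethylchromane | CC1(C)Oc2c(OCOC)cc(Br)cc2[C@H](O[Si](C)(C)C(C)(C)C)[C@H]1O[Si](C)(C)C(C)(C)C | intermediate
10 | [(3R,4S)-3,4-bis(tert-butyldimethylsilyloxy)-8-(methoxymethoxy)-2,2-dimethylchroman-6-yl]lithium (not isolated) | CC1(C)Oc2c(OCOC)cc([Li])cc2[C@H](O[Si](C)(C)C(C)(C)C)[C@H]1O[Si](C)(C)C(C)(C)C | intermediate
11 | lithium [(3R,4S)-3,4-bis(tert-butyldimethylsilyloxy)-8-(methoxymethoxy)-2,2-dimethylchroman-6-yl]triisopropoxyborate (not isolated) | CC1(C)Oc2c(OCOC)cc([B-](OC(C)C)(OC(C)C)OC(C)C)cc2[C@H](O[Si](C)(C)C(C)(C)C)[C@H]1O[Si](C)(C)C(C)(C)C.[Li+] | intermediate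
12 | [(3R,4S)-3,4-bis(tert-butyldimethylsilyloxy)-8-(methoxymethoxy)-2,2-dimethylchroman-6-yl]boronic acid | CC1(C)Oc2c(OCOC)cc(B(O)O)cc2[C@H](O[Si](C)(C)C(C)(C)C)[C@H]1O[Si](C)(C)C(C)(C)C | intermediate
13 | 7-hydroxy-4H-chromen-4-one | O=c1ccoc2cc(O)ccc12 | starting material
14 | 7-(methoxymethoxy)-4H-chromen-4-one | COCOc1ccc2c(c1)occc2=O | intermediate
15 | (2S)-2-[(3R,4S)-3,4-bis(tert-butyldimethylsilyloxy)-8-(methoxymethoxy)-2,2-dimethylchroman-6-yl]-7-(methoxymethoxy)chroman-4-one | CC1(C)Oc2c(OCOC)cc([C@@H]3CC(=O)c4ccc(OCOC)cc4O3)cc2[C@H](O[Si](C)(C)C(C)(C)C)[C@H]1O[Si](C)(C)C(C)(C)C | intermediate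
16 | (2S)-7-hydroxy-2-[(3R,4S)-3,4,8-trihydroxy-2,2-dimethylchroman-6-yl]chroman-4-one | CC1(C)Oc2c(O)cc([C@@H]3CC(=O)c4ccc(O)cc4O3)cc2[C@H](O)[C@H]1O | target

## Step count and risks

Total: 11 steps. Longest linear sequence: 10 steps (steps 1–8, 10 and 11, from 1); step 9 is a one-step side branch.

**Step 5 (key step).** The most likely failure is loss of configurational purity at C3. The carbene may discriminate the faces of an aldehyde acceptor less well than those of the ketone acceptors it is known for, and the secondary ketol can enolise through its enediol under the basic catalyst. A second failure is engagement of the aliphatic aldehyde by the carbene. The α-aryloxide can then be expelled (internal redox to an aryl ester), a known path for α-aryloxy aldehydes once their Breslow intermediate forms.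

Fallback, from 2 back to 8: addition of 2-methylprop-1-enylmagnesium bromide (2.5 equiv, THF, 0 °C) to 2 would give 4-bromo-2-(1-hydroxy-3-methylbut-2-en-1-yl)-6-(methoxymethoxy)phenol F1. Cyclodehydration through the o-quinone methide and oxa-6π electrocyclisation (cat. pyridinium p-toluenesulfonate, toluene, 80 °C) would give 6-bromo-8-(methoxymethoxy)-2,2-dimethyl-2H-chromene F2. Jacobsen epoxidation with (R,R)-(salen)MnCl (salen = N,N′-bis(3,5-di-tert-butylsalicylidene)cyclohexane-1,2-diamine dianion), NaOCl and 4-phenylpyridine N-oxide is expected to give (3R,4R)-6-bromo-3,4-epoxy-8-(methoxymethoxy)-2,2-dimethylchromane F3. Dilute HClO4 in aqueous THF at 0 °C should open it at the benzylic carbon, mainly with inversion, to the trans-diol 8.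

**Step 2.** The most likely failure is a stalled O-alkylation. The phenoxide is flanked by the formyl and MOM-oxy groups, the electrophile is tertiary, and the bromo ester is consumed by elimination to the methacrylate.

Fallback, from 2 back to 6: copper-catalysed propargylation of 2 with 3-chloro-3-methylbut-1-yne (cat. CuCl2, DBU, MeCN, 0 °C), which proceeds through a cationic copper–allenylidene and so tolerates hindered phenoxides, would give 5-bromo-3-(methoxymethoxy)-2-[(2-methylbut-3-yn-2-yl)oxy]benzaldehyde F4. Lindlar-type semihydrogenation (H2, Pd/CaCO3 poisoned with Pb(OAc)2, quinoline) would give 5-bromo-3-(methoxymethoxy)-2-[(2-methylbut-3-en-2-yl)oxy]benzaldehyde F5. Ozonolysis (O3, CH2Cl2, −78 °C; PPh3) would then give 6 directly, replacing steps 2–4.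

**Step 6.** The most likely failure is incomplete hydroxyl direction. Slow ligand exchange at the hindered C3 hydroxyl, or slow hydride transfer to the electron-rich chromanone carbonyl, lets undirected reduction compete. Attack anti to the pseudo-axial C2 methyl group then gives the cis-diol (poor facial selectivity).

Fallback, from 7 back to 8: undirected reduction (NaBH4, MeOH, −40 °C) should favour (3R,4R)-6-bromo-8-(methoxymethoxy)-2,2-dimethylchromane-3,4-diol F6. A Mitsunobu reaction (4-nitrobenzoic acid, PPh3, diisopropyl azodicarboxylate) can take place only at the benzylic C4, since C3 is neopentylic, and with inversion. It would give (3R,4S)-6-bromo-3-hydroxy-8-(methoxymethoxy)-2,2-dimethylchroman-4-yl 4-nitrobenzoate F7, and K2CO3 in MeOH would then give 8. Any cis-diol formed as a by-product of step 6 can be recycled the same way.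

**Step 10.** The most likely failure is protodeboronation (and homocoupling) of the electron-rich boronic acid outrunning insertion into a chromone whose C2=C3 bond is deactivated by the C7 oxygen. A second is lower facial selectivity than with the parent chromone. Partial loss of acid-labile groups at 60 °C is tolerable, because step 11 removes them in any case.

Fallback, from 9 back to 15, without boron or palladium: lithium–bromine exchange on 9 and a DMF quench would give (3R,4S)-3,4-bis(tert-butyldimethylsilyloxy)-8-(methoxymethoxy)-2,2-dimethylchromane-6-carbaldehyde F8. Claisen–Schmidt condensation (KOH, EtOH) with 1-[2-hydroxy-4-(methoxymethoxy)phenyl]ethan-1-one F9 (from 2,4-dihydroxyacetophenone, MOMCl, K2CO3, acetone) would give (E)-3-[(3R,4S)-3,4-bis(tert-butyldimethylsilyloxy)-8-(methoxymethoxy)-2,2-dimethylchroman-6-yl]-1-[2-hydroxy-4-(methoxymethoxy)phenyl]prop-2-en-1-one F10. NaOAc in refluxing EtOH would close ring C without control, giving 15 together with its epimer (2R)-2-[(3R,4S)-3,4-bis(tert-butyldimethylsilyloxy)-8-(methoxymethoxy)-2,2-dimethylchroman-6-yl]-7-(methoxymethoxy)chroman-4-one F11. The two are diastereomers and may separate on silica; if they do not, a Noyori-type transfer hydrogenation with kinetic resolution (Cp*RhCl[(R,R)-TsDPEN], HCO2H/Et3N) should reduce the (2R)-ketone faster, to (2R,4R)-2-[(3R,4S)-3,4-bis(tert-butyldimethylsilyloxy)-8-(methoxymethoxy)-2,2-dimethylchroman-6-yl]-7-(methoxymethoxy)chroman-4-ol F12. This alcohol is separable from the unreacted ketone 15, at the cost of half the material.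

**Step 11.** The most likely failure is ionisation at the benzylic C4 under the acid needed for the aryl MOM ethers, with epimerisation to the cis-diol or dehydration.

Fallback, from 15 back to 16, in two stages so that the diol is released by fluoride and not by protic acid: Bu4NF buffered with AcOH (THF, 0 °C to rt) would give (2S)-2-[(3R,4S)-3,4-dihydroxy-8-(methoxymethoxy)-2,2-dimethylchroman-6-yl]-7-(methoxymethoxy)chroman-4-one F13. The two aryl MOM ethers are then cleaved on a solid acid without a solvolytic medium (NaHSO4·SiO2, CH2Cl2, rt), a method selective for phenolic MOM ethers, to give 16.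

## Further compounds

F1 | step 5 | 4-bromo-2-(1-hydroxy-3-methylbut-2-en-1-yl)-6-(methoxymethoxy)phenol | CC(C)=CC(O)c1cc(Br)cc(OCOC)c1O
F2 | step 5 | 6-bromo-8-(methoxymethoxy)-2,2-dimethyl-2H-chromene | CC1(C)C=Cc2cc(Br)cc(OCOC)c2O1
F3 | step 5 | (3R,4R)-6-bromo-3,4-epoxy-8-(methoxymethoxy)-2,2-dimethylchromane | CC1(C)Oc2c(OCOC)cc(Br)cc2[C@H]3O[C@@H]13
F4 | step 2 | 5-bromo-3-(methoxymethoxy)-2-[(2-methylbut-3-yn-2-yl)oxy]benzaldehyde | O=Cc1cc(Br)cc(OCOC)c1OC(C)(C)C#C
F5 | step 2 | 5-bromo-3-(methoxymethoxy)-2-[(2-methylbut-3-en-2-yl)oxy]benzaldehyde | O=Cc1cc(Br)cc(OCOC)c1OC(C)(C)C=C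
F6 | step 6 | (3R,4R)-6-bromo-8-(methoxymethoxy)-2,2-dimethylchromane-3,4-diol (cis) | CC1(C)Oc2c(OCOC)cc(Br)cc2[C@@H](O)[C@H]1O
F7 | step 6 | (3R,4S)-6-bromo-3-hydroxy-8-(methoxymethoxy)-2,2-dimethylchroman-4-yl 4-nitrobenzoate | CC1(C)Oc2c(OCOC)cc(Br)cc2[C@H](OC(=O)c3ccc(cc3)[N+](=O)[O-])[C@H]1O
F8 | step 10 | (3R,4S)-3,4-bis(tert-butyldimethylsilyloxy)-8-(methoxymethoxy)-2,2-dimethylchromane-6-carbaldehyde | CC1(C)Oc2c(OCOC)cc(C=O)cc2[C@H](O[Si](C)(C)C(C)(C)C)[C@H]1O[Si](C)(C)C(C)(C)C
F9 | step 10 | 1-[2-hydroxy-4-(methoxymethoxy)phenyl]ethan-1-one | CC(=O)c1ccc(OCOC)cc1O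
F10 | step 10 | (E)-3-[(3R,4S)-3,4-bis(tert-butyldimethylsilyloxy)-8-(methoxymethoxy)-2,2-dimethylchroman-6-yl]-1-[2-hydroxy-4-(methoxymethoxy)phenyl]prop-2-en-1-one | CC1(C)Oc2c(OCOC)cc(/C=C/C(=O)c3ccc(OCOC)cc3O)cc2[C@H](O[Si](C)(C)C(C)(C)C)[C@H]1O[Si](C)(C)C(C)(C)C
F11 | step 10 | (2R)-2-[(3R,4S)-3,4-bis(tert-butyldimethylsilyloxy)-8-(methoxymethoxy)-2,2-dimethylchroman-6-yl]-7-(methoxymethoxy)chroman-4-one | CC1(C)Oc2c(OCOC)cc([C@H]3CC(=O)c4ccc(OCOC)cc4O3)cc2[C@H](O[Si](C)(C)C(C)(C)C)[C@H]1O[Si](C)(C)C(C)(C)C
F12 | step 10 | (2R,4R)-2-[(3R,4S)-3,4-bis(tert-butyldimethylsilyloxy)-8-(methoxymethoxy)-2,2-dimethylchroman-6-yl]-7-(methoxymethoxy)chroman-4-ol | CC1(C)Oc2c(OCOC)cc([C@H]3C[C@@H](O)c4ccc(OCOC)cc4O3)cc2[C@H](O[Si](C)(C)C(C)(C)C)[C@H]1O[Si](C)(C)C(C)(C)C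
F13 | step 11 | (2S)-2-[(3R,4S)-3,4-dihydroxy-8-(methoxymethoxy)-2,2-dimethylchroman-6-yl]-7-(methoxymethoxy)chroman-4-one | CC1(C)Oc2c(OCOC)cc([C@@H]3CC(=O)c4ccc(OCOC)cc4O3)cc2[C@H](O)[C@H]1O
A1 | alternative 1 | (2S,4S)-7-(methoxymethoxy)-2-[8-(methoxymethoxy)-2,2-dimethyl-2H-chromen-6-yl]chroman-4-ol | CC1(C)Oc2c(OCOC)cc([C@@H]3C[C@H](O)c4ccc(OCOC)cc4O3)cc2C=C1
A2 | alternative 1 | (1S,3S)-1-[2-bromo-4-(methoxymethoxy)phenyl]-3-[8-(methoxymethoxy)-2,2-dimethyl-2H-chromen-6-yl]propane-1,3-diol | CC1(C)Oc2c(OCOC)cc([C@@H](O)C[C@H](O)c3ccc(OCOC)cc3Br)cc2C=C1
A3 | alternative 2 | (2S)-7-hydroxy-2-[(3R,4S)-3,4,8-tris(methoxymethoxy)-2,2-dimethylchroman-6-yl]chroman-4-one | CC1(C)Oc2c(OCOC)cc([C@@H]3CC(=O)c4ccc(O)cc4O3)cc2[C@H](OCOC)[C@H]1OCOC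
A4 | alternative 2 | (2S)-6-[(3E)-4-methoxy-2-oxobut-3-en-1-yl]-2-[(3R,4S)-3,4,8-tris(methoxymethoxy)-2,2-dimethylchroman-6-yl]-2,3-dihydro-4H-pyran-4-one | CC1(C)Oc2c(OCOC)cc([C@@H]3CC(=O)C=C(CC(=O)/C=C/OC)O3)cc2[C@H](OCOC)[C@H]1OCOC
A5 | alternative 3 | (3R,4S)-6-bromo-4-(tert-butyldimethylsilyloxy)-8-(methoxymethoxy)-2,2-dimethylchroman-3-ol | CC1(C)Oc2c(OCOC)cc(Br)cc2[C@H](O[Si](C)(C)C(C)(C)C)[C@H]1O
A6 | alternative 3 | 4-bromo-2-{(S)-(tert-butyldimethylsilyloxy)[(2R)-3,3-dimethyloxiran-2-yl]methyl}-6-(methoxymethoxy)phenol | Oc1c(OCOC)cc(Br)cc1[C@H](O[Si](C)(C)C(C)(C)C)[C@H]2OC2(C)C
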